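**Plan**

1. Retrosynthesis: cut the lactone C3–CH2 bond to the central phenol ring (ring B) of the open diol unit, then the lactone C4–CH2 bond to the dihydrobenzofuran. This leaves a C4 butenolide, benzylic bromide 24 and aryl dithiane 19. Both aryl pieces are cut at the ArCH(O)–CH(Ar)CH2O bond (aldol), and 19 also at the dihydrofuran O–C2 bond.
2. Enabling feature: in the γ-butyrolactone ring, C4 (β to C2=O) and C3 (α) each carry one benzylic CH2, trans to each other, and C5 is a bare OCH2. A 2(5H)-furanone can therefore accept a benzyl anion equivalent at C4 and then a benzyl bromide at C3 of the enolate so formed, while C5 carries a removable menthyloxy group.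
3. Forward: one anti-aldol adduct (12, then phenol 15) serves both halves. Branch A closes the dihydrofuran ring (O–C2) and ends as dithiane 19; branch B stays open and ends as bromide 24.
4. Dithiane 19, furanone 27 and bromide 24 are joined in one flask. The lactone ring is brought in intact and only trimmed afterwards (C–S cleavage, C5–O removal), followed by global desilylation.
5. Stereochemistry: the (1S,2S) carbinol/aryl pair comes from (S)-4-benzyl-2-oxazolidinone (anti-aldol). Dihydrobenzofuran C2 (R) arises by inversion of that same 1S carbinol, with C3 (S) carried over. Lactone C4 is set by the C5 menthyloxy acetal of 27, and C3 by C4 (trans).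

Key step: step 17

Remark: the target is read as a (3S,4S)-lactone bearing a (2R,3S)-trans-dihydrobenzofuran and a (1S,2S)-1,2-diarylpropane-1,3-diol unit. TBS = tert-butyldimethylsilyl, TIPS = triisopropylsilyl, TBSO/TIPSO = the corresponding silyloxy groups, menthyl = (1S,2R,5S)-2-isopropyl-5-methylcyclohexyl. Aryl silyl ethers are expected to survive steps 14, 18 and 19; any lost there would be removed in step 20 anyway.

**Route**

Step 1
Reactants: 1 5-bromo-2-hydroxy-3-methoxybenzaldehyde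
Product: 2 2-(allyloxy)-5-bromo-3-methoxybenzaldehyde
Conditions: allyl bromide, K2CO3, DMF, rt
Reagents that add atoms: allyl bromide, C=CCBr
Why: Williamson etherification of the phenoxide; the allyl ether masks the ring B phenol through the enolate chemistry and can later be removed without acid, strong base or hydrogen.

Step 2
Reactants: 2 2-(allyloxy)-5-bromo-3-methoxybenzaldehyde
Product: 3 1-(allyloxy)-4-bromo-2-methoxy-6-(2-methoxyvinyl)benzene (E/Z mixture)
Conditions: Ph3P(CH2OMe)Cl, KOt-Bu, THF, 0 °C → rt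
Reagents that add atoms: (methoxymethyl)triphenylphosphonium chloride, COC[P+](c1ccccc1)(c1ccccc1)c1ccccc1.[Cl-]
Why: Wittig methoxymethylenation adds the one carbon needed for the arylacetic acid; both alkene isomers converge in step 3.

Step 3
Reactants: 3 1-(allyloxy)-4-bromo-2-methoxy-6-(2-methoxyvinyl)benzene
Product: 5 2-(2-allyloxy-5-bromo-3-methoxyphenyl)acetic acid, via arylacetaldehyde 4 (not isolated)
Conditions: 2 M HCl, THF, rt; then NaClO2, NaH2PO4, 2-methyl-2-butene, t-BuOH/H2O, 0 °C → rt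
Reagents that add atoms: water, O; sodium chlorite, [Na+].[O-]Cl=O
Why: enol ether hydrolysis followed at once by Pinnick oxidation avoids handling the self-condensing arylacetaldehyde; the scavenger protects the allyl ether from hypochlorous acid.

Step 4
Reactants: 5 2-(2-allyloxy-5-bromo-3-methoxyphenyl)acetic acid; 6 (S)-4-benzyl-2-oxazolidinone
Product: 8 (S)-3-[2-(2-allyloxy-5-bromo-3-methoxyphenyl)acetyl]-4-benzyloxazolidin-2-one, via pivalic mixed anhydride 7 (not isolated)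
Conditions: t-BuCOCl, Et3N, THF, −20 °C; then LiCl, 6, −20 °C → rt
Reagents that add atoms: none
Why: N-acylation of the oxazolidinone through the mixed anhydride, which is attacked at the less hindered arylacetyl carbonyl (standard auxiliary loading).

Step 5
Reactants: 9 vanillin
Product: 10 3-methoxy-4-(triisopropylsilyloxy)benzaldehyde
Conditions: i-Pr3SiCl, imidazole, DMF, rt
Reagents that add atoms: triisopropylsilyl chloride, CC(C)[Si](Cl)(C(C)C)C(C)C
Why: phenol silylation; the aryl TIPS ether tolerates organolithiums, hydrides and mild base and is removed by fluoride at the end.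

Step 6
Reactants: 8 (S)-3-[2-(2-allyloxy-5-bromo-3-methoxyphenyl)acetyl]-4-benzyloxazolidin-2-one; 10 3-methoxy-4-(triisopropylsilyloxy)benzaldehyde
Product: 12 (S)-4-benzyl-3-[(2R,3S)-2-(2-allyloxy-5-bromo-3-methoxyphenyl)-3-hydroxy-3-(3-methoxy-4-TIPSO-phenyl)propanoyl]oxazolidin-2-one (anti), via aldol trimethylsilyl ether 11 (not isolated)
Conditions: MgCl2 (20 mol %), Et3N, Me3SiCl, EtOAc, rt; then MeOH, cat. CF3CO2H, 0 °C
Reagents that add atoms: none
Why: magnesium halide-catalysed direct anti-aldol of an N-acyloxazolidinone (Evans type): soft enolization gives the chelated Z magnesium enolate, the non-enolizable aryl aldehyde adds through a boat transition state on the face opposite the auxiliary benzyl group (2R) with anti simple selectivity (3S), and silylation of the aldolate makes the addition irreversible.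

Step 7
Reactants: 12 anti-aldol adduct
Product: 13 (1S,2S)-2-(2-allyloxy-5-bromo-3-methoxyphenyl)-1-(3-methoxy-4-TIPSO-phenyl)propane-1,3-diol
Conditions: LiBH4, MeOH (1 equiv), THF, 0 °C
Reagents that add atoms: none
Why: reductive cleavage of the imide to the primary alcohol, with recovery of the auxiliary, under conditions too mild for retro-aldol or epimerization of the aryl-bearing carbon.

Step 8
Reactants: 13 (1S,2S)-diol
Product: 14 (1S,2S)-2-(2-allyloxy-5-bromo-3-methoxyphenyl)-3-(TBSO)-1-(3-methoxy-4-TIPSO-phenyl)propan-1-ol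
Conditions: t-BuMe2SiCl, imidazole, CH2Cl2, 0 °C
Reagents that add atoms: tert-butyldimethylsilyl chloride, CC(C)(C)[Si](C)(C)Cl
Why: the primary hydroxyl is silylated much faster than the hindered secondary benzylic one.

Step 9
Reactants: 14 primary TBS ether
Product: 15 (1S,2S)-2-(5-bromo-2-hydroxy-3-methoxyphenyl)-3-(TBSO)-1-(3-methoxy-4-TIPSO-phenyl)propan-1-ol
Conditions: Pd(PPh3)4 (5 mol %), morpholine, THF, rt
Reagents that add atoms: none
Why: Tsuji–Trost deallylation: zerovalent palladium ionizes the aryl allyl ether and morpholine traps the allyl unit, while the electron-rich aryl bromide is inert at room temperature.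

Step 10
Reactants: 15 phenol alcohol
Product: 16 (2R,3S)-5-bromo-3-(TBSO-methyl)-7-methoxy-2-(3-methoxy-4-TIPSO-phenyl)-2,3-dihydrobenzofuran
Conditions: PPh3, DIAD, THF, 0 °C → rt
Reagents that add atoms: none
Why: intramolecular Mitsunobu etherification (5-exo-tet): the only free alcohol is activated and displaced by the ring B phenoxide with inversion (1S carbinol → 2R), giving the trans ring; any ionization to the benzylic cation would also close anti to the C3 substituent.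

Step 11
Reactants: 16 dihydrobenzofuran bromide
Product: 18 (2R,3S)-3-(TBSO-methyl)-7-methoxy-2-(3-methoxy-4-TIPSO-phenyl)-2,3-dihydrobenzofuran-5-carbaldehyde, via aryllithium 17 (not isolated)
Conditions: n-BuLi, THF, −78 °C; DMF, −78 → 0 °C; H2O
Reagents that add atoms: N,N-dimethylformamide, CN(C)C=O
Why: bromine–lithium exchange followed by formylation; no acidic proton or electrophilic group is present and the silyl ethers tolerate butyllithium at −78 °C.

Step 12
Reactants: 18 dihydrobenzofuran aldehyde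
Product: 19 2-[(2R,3S)-3-(TBSO-methyl)-7-methoxy-2-(3-methoxy-4-TIPSO-phenyl)-2,3-dihydrobenzofuran-5-yl]-1,3-dithiane
Conditions: HS(CH2)3SH, I2 (10 mol %), CH2Cl2, 0 °C → rt
Reagents that add atoms: propane-1,3-dithiol, SCCCS
Why: iodine-catalysed thioacetalization is mild enough for the primary TBS ether and the benzylic ether of the dihydrofuran; the dithiane turns the aldehyde carbon into a benzyl anion equivalent.

Step 13
Reactants: 15 phenol alcohol
Product: 20 (1S,2S)-2-[5-bromo-3-methoxy-2-(TBSO)phenyl]-1-(3-methoxy-4-TIPSO-phenyl)propane-1,3-diol bis-TBS ether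
Conditions: t-BuMe2SiOTf, 2,6-lutidine, CH2Cl2, 0 °C → rt
Reagents that add atoms: tert-butyldimethylsilyl triflate, CC(C)(C)[Si](C)(C)OS(=O)(=O)C(F)(F)F
Why: the silyl triflate caps both the hindered phenol and the secondary benzylic alcohol, so the open-chain half carries only fluoride-labile groups.

Step 14
Reactants: 20 fully silylated aryl bromide
Product: 23 {3-[(1S,2S)-1,3-bis(TBSO)-1-(3-methoxy-4-TIPSO-phenyl)propan-2-yl]-5-methoxy-4-(TBSO)phenyl}methanol, via aryllithium 21 (not isolated), via benzaldehyde 22 (not isolated)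
Conditions: n-BuLi, THF, −78 °C; DMF, −78 → 0 °C; then MeOH, NaBH4, 0 °C
Reagents that add atoms: N,N-dimethylformamide, CN(C)C=O
Why: bromine–lithium exchange and formylation as in step 11, with the aldehyde released by methanol and reduced in the same flask by borohydride.

Step 15
Reactants: 23 benzylic alcohol
Product: 24 3-[(1S,2S)-1,3-bis(TBSO)-1-(3-methoxy-4-TIPSO-phenyl)propan-2-yl]-5-methoxy-4-(TBSO)benzyl bromide
Conditions: CBr4, PPh3, CH2Cl2, 0 °C
Reagents that add atoms: carbon tetrabromide, BrC(Br)(Br)Br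
Why: Appel bromination under neutral conditions; the p-silyloxybenzyl bromide is used without storage.

Step 16
Reactants: 25 5-hydroxy-2(5H)-furanone; 26 (1S,2R,5S)-(+)-menthol
Product: 27 (5S)-5-[(1S,2R,5S)-menthyloxy]-2(5H)-furanone
Conditions: cat. camphorsulfonic acid, toluene, reflux (Dean–Stark); crystallization from petroleum ether, −20 °C
Reagents that add atoms: none
Why: acid-catalysed acetalization of the lactol; the C5 epimers equilibrate through the oxocarbenium ion and the (5S) diastereomer, the mirror image of the well-known crystalline (5R)-(l-menthyloxy) compound, is collected by crystallization.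

Step 17
Reactants: 19 aryl dithiane; 27 (5S)-5-menthyloxy-2(5H)-furanone; 24 benzylic bromide
Product: 30 (3S,4S,5S)-3-{3-[(1S,2S)-1,3-bis(TBSO)-1-(3-methoxy-4-TIPSO-phenyl)propan-2-yl]-5-methoxy-4-(TBSO)benzyl}-4-{2-[(2R,3S)-3-(TBSO-methyl)-7-methoxy-2-(3-methoxy-4-TIPSO-phenyl)-2,3-dihydrobenzofuran-5-yl]-1,3-dithian-2-yl}-5-menthyloxydihydrofuran-2(3H)-one, via lithiated dithiane 28 (not isolated), via lactone lithium enolate 29 (not isolated)
Conditions: 19, n-BuLi, THF, −78 → −20 °C; 27, −78 °C; then 24, DMPU, −78 °C → rt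
Reagents that add atoms: none
Why: butyllithium removes the dithiane C2 proton, the sulfur-stabilized anion 28 adds 1,4 to C4 of furanone 27 to give lactone enolate 29, and 29 is C-benzylated at C3 by bromide 24 in an SN2 step, forming the lactone C3–CH2 bond to ring B. The closest known reaction type is the tandem conjugate addition–enolate alkylation of lithiated 2-aryl-1,3-dithianes with 5-alkoxy-2(5H)-furanones and benzylic bromides, used for trans-dibenzylbutyrolactone lignans. No ring is closed; the lactone ring enters intact from 27. C4 is set by the C5 menthyloxy group (addition anti to it) and C3 by the new, very bulky C4 substituent (alkylation trans to it), while C5 is untouched. The step needs 1,4- over 1,2-addition, which the soft delocalized dithiane anion secures, and C-monoalkylation, favoured by the unhindered benzylic bromide (two ortho hydrogens) and by the quaternary dithiane carbon next to C3. Every hydroxyl is silylated, so no proton source can quench 28 or 29.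

Step 18
Reactants: 30 coupled dithiane lactone acetal
Product: 31 (3S,4S,5S)-3-{3-[(1S,2S)-1,3-bis(TBSO)-1-(3-methoxy-4-TIPSO-phenyl)propan-2-yl]-5-methoxy-4-(TBSO)benzyl}-4-{[(2R,3S)-3-(TBSO-methyl)-7-methoxy-2-(3-methoxy-4-TIPSO-phenyl)-2,3-dihydrobenzofuran-5-yl]methyl}-5-menthyloxydihydrofuran-2(3H)-one
Conditions: NiCl2·6H2O, NaBH4, MeOH/THF, 0 °C
Reagents that add atoms: none
Why: nickel boride desulfurization turns the dithiane carbon into the benzylic CH2 at 0 °C, conditions under which benzylic C–O bonds, silyl ethers and the lactone should persist; no stereocenter is involved.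

Step 19
Reactants: 31 lactone acetal
Product: 34 (3S,4S)-3-{3-[(1S,2S)-1,3-bis(TBSO)-1-(3-methoxy-4-TIPSO-phenyl)propan-2-yl]-5-methoxy-4-(TBSO)benzyl}-4-{[(2R,3S)-3-(TBSO-methyl)-7-methoxy-2-(3-methoxy-4-TIPSO-phenyl)-2,3-dihydrobenzofuran-5-yl]methyl}dihydrofuran-2(3H)-one, via aldehyde carboxylate 32 (not isolated), via hydroxy carboxylate 33 (not isolated)
Conditions: NaBH4, KOH, THF/EtOH/H2O, 0 °C; then 1 M HCl to pH 3, 0 °C → rt
Reagents that add atoms: none
Why: hydroxide opens the acylal-type lactone at C2, the C5 hemiacetal loses mentholate to give an aldehyde that borohydride reduces at once, and mild acidification relactonizes the γ-hydroxy acid, so C2 stays the carbonyl next to C3 and C5 becomes the OCH2 without touching C3 or C4.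

Step 20
Reactants: 34 hexasilylated lactone
Product: 35 target CNP0186558.3
Conditions: Bu4NF, AcOH (1:1, excess), THF, 0 °C → rt
Reagents that add atoms: none
Why: buffered fluoride cleaves the four TBS and two TIPS ethers in one operation; the near-neutral medium avoids both phenoxide-driven quinone methide formation and acid-driven cyclization of the free 1,3-diol/phenol unit, and the trans lactone is the stable epimer.

**Compound list**

1 | 5-bromo-2-hydroxy-3-methoxybenzaldehyde | COc1cc(Br)cc(C=O)c1O | starting material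
2 | 2-(allyloxy)-5-bromo-3-methoxybenzaldehyde | COc1cc(Br)cc(C=O)c1OCC=C | intermediate
3 | 1-(allyloxy)-4-bromo-2-methoxy-6-(2-methoxyvinyl)benzene (E/Z) | COC=Cc1cc(Br)cc(OC)c1OCC=C | intermediate
4 | 2-(2-allyloxy-5-bromo-3-methoxyphenyl)acetaldehyde | O=CCc1cc(Br)cc(OC)c1OCC=C | intermediate
5 | 2-(2-allyloxy-5-bromo-3-methoxyphenyl)acetic acid | OC(=O)Cc1cc(Br)cc(OC)c1OCC=C | intermediate
6 | (S)-4-benzyl-2-oxazolidinone | O=C1N[C@@H](Cc2ccccc2)CO1 | starting material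
7 | mixed anhydride of 5 with pivalic acid | CC(C)(C)C(=O)OC(=O)Cc1cc(Br)cc(OC)c1OCC=C | intermediate
8 | (S)-3-[2-(2-allyloxy-5-bromo-3-methoxyphenyl)acetyl]-4-benzyloxazolidin-2-one | COc1cc(Br)cc(CC(=O)N2C(=O)OC[C@@H]2Cc2ccccc2)c1OCC=C | intermediate
9 | vanillin | COc1cc(C=O)ccc1O | starting material
10 | 3-methoxy-4-(triisopropylsilyloxy)benzaldehyde | COc1cc(C=O)ccc1O[Si](C(C)C)(C(C)C)C(C)C | intermediate
11 | trimethylsilyl ether of aldol adduct 12 | COc1cc([C@@H](O[Si](C)(C)C)[C@H](C(=O)N2C(=O)OC[C@@H]2Cc2ccccc2)c2cc(Br)cc(OC)c2OCC=C)ccc1O[Si](C(C)C)(C(C)C)C(C)C | intermediate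
12 | (S)-4-benzyl-3-[(2R,3S)-2-(2-allyloxy-5-bromo-3-methoxyphenyl)-3-hydroxy-3-(3-methoxy-4-TIPSO-phenyl)propanoyl]oxazolidin-2-one | COc1cc([C@@H](O)[C@H](C(=O)N2C(=O)OC[C@@H]2Cc2ccccc2)c2cc(Br)cc(OC)c2OCC=C)ccc1O[Si](C(C)C)(C(C)C)C(C)C | intermediate
13 | (1S,2S)-2-(2-allyloxy-5-bromo-3-methoxyphenyl)-1-(3-methoxy-4-TIPSO-phenyl)propane-1,3-diol | COc1cc([C@@H](O)[C@H](CO)c2cc(Br)cc(OC)c2OCC=C)ccc1O[Si](C(C)C)(C(C)C)C(C)C | intermediate
14 | (1S,2S)-2-(2-allyloxy-5-bromo-3-methoxyphenyl)-3-(TBSO)-1-(3-methoxy-4-TIPSO-phenyl)propan-1-ol | COc1cc([C@@H](O)[C@H](CO[Si](C)(C)C(C)(C)C)c2cc(Br)cc(OC)c2OCC=C)ccc1O[Si](C(C)C)(C(C)C)C(C)C | intermediate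
15 | (1S,2S)-2-(5-bromo-2-hydroxy-3-methoxyphenyl)-3-(TBSO)-1-(3-methoxy-4-TIPSO-phenyl)propan-1-ol | COc1cc([C@@H](O)[C@H](CO[Si](C)(C)C(C)(C)C)c2cc(Br)cc(OC)c2O)ccc1O[Si](C(C)C)(C(C)C)C(C)C | intermediate
16 | (2R,3S)-5-bromo-3-(TBSO-methyl)-7-methoxy-2-(3-methoxy-4-TIPSO-phenyl)-2,3-dihydrobenzofuran | Brc1cc(OC)c2c(c1)[C@@H](CO[Si](C)(C)C(C)(C)C)[C@H](c1ccc(O[Si](C(C)C)(C(C)C)C(C)C)c(OC)c1)O2 | intermediate
17 | 5-lithio analogue of 16 | [Li]c1cc(OC)c2c(c1)[C@@H](CO[Si](C)(C)C(C)(C)C)[C@H](c1ccc(O[Si](C(C)C)(C(C)C)C(C)C)c(OC)c1)O2 | intermediate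
18 | (2R,3S)-3-(TBSO-methyl)-7-methoxy-2-(3-methoxy-4-TIPSO-phenyl)-2,3-dihydrobenzofuran-5-carbaldehyde | O=Cc1cc(OC)c2c(c1)[C@@H](CO[Si](C)(C)C(C)(C)C)[C@H](c1ccc(O[Si](C(C)C)(C(C)C)C(C)C)c(OC)c1)O2 | intermediate
19 | 2-[(2R,3S)-3-(TBSO-methyl)-7-methoxy-2-(3-methoxy-4-TIPSO-phenyl)-2,3-dihydrobenzofuran-5-yl]-1,3-dithiane | C1(SCCCS1)c1cc(OC)c2c(c1)[C@@H](CO[Si](C)(C)C(C)(C)C)[C@H](c1ccc(O[Si](C(C)C)(C(C)C)C(C)C)c(OC)c1)O2 | intermediate
20 | (1S,2S)-2-[5-bromo-3-methoxy-2-(TBSO)phenyl]-1-(3-methoxy-4-TIPSO-phenyl)propane-1,3-diol bis-TBS ether | COc1cc([C@@H](O[Si](C)(C)C(C)(C)C)[C@H](CO[Si](C)(C)C(C)(C)C)c2cc(Br)cc(OC)c2O[Si](C)(C)C(C)(C)C)ccc1O[Si](C(C)C)(C(C)C)C(C)C | intermediate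
21 | aryllithium from 20 (lithium in place of bromine) | COc1cc([C@@H](O[Si](C)(C)C(C)(C)C)[C@H](CO[Si](C)(C)C(C)(C)C)c2cc([Li])cc(OC)c2O[Si](C)(C)C(C)(C)C)ccc1O[Si](C(C)C)(C(C)C)C(C)C | intermediate
22 | 3-[(1S,2S)-1,3-bis(TBSO)-1-(3-methoxy-4-TIPSO-phenyl)propan-2-yl]-5-methoxy-4-(TBSO)benzaldehyde | COc1cc([C@@H](O[Si](C)(C)C(C)(C)C)[C@H](CO[Si](C)(C)C(C)(C)C)c2cc(C=O)cc(OC)c2O[Si](C)(C)C(C)(C)C)ccc1O[Si](C(C)C)(C(C)C)C(C)C | intermediate
23 | {3-[(1S,2S)-1,3-bis(TBSO)-1-(3-methoxy-4-TIPSO-phenyl)propan-2-yl]-5-methoxy-4-(TBSO)phenyl}methanol | COc1cc([C@@H](O[Si](C)(C)C(C)(C)C)[C@H](CO[Si](C)(C)C(C)(C)C)c2cc(CO)cc(OC)c2O[Si](C)(C)C(C)(C)C)ccc1O[Si](C(C)C)(C(C)C)C(C)C | intermediate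
24 | 3-[(1S,2S)-1,3-bis(TBSO)-1-(3-methoxy-4-TIPSO-phenyl)propan-2-yl]-5-methoxy-4-(TBSO)benzyl bromide | COc1cc([C@@H](O[Si](C)(C)C(C)(C)C)[C@H](CO[Si](C)(C)C(C)(C)C)c2cc(CBr)cc(OC)c2O[Si](C)(C)C(C)(C)C)ccc1O[Si](C(C)C)(C(C)C)C(C)C | intermediate
25 | 5-hydroxy-2(5H)-furanone | O=C1C=CC(O)O1 | starting material
26 | (1S,2R,5S)-(+)-menthol | CC(C)[C@H]1CC[C@H](C)C[C@@H]1O | starting material
27 | (5S)-5-[(1S,2R,5S)-menthyloxy]-2(5H)-furanone | O=C1C=C[C@@H](O[C@H]2C[C@@H](C)CC[C@@H]2C(C)C)O1 | intermediate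
28 | 2-lithio derivative of dithiane 19 | [Li]C1(SCCCS1)c1cc(OC)c2c(c1)[C@@H](CO[Si](C)(C)C(C)(C)C)[C@H](c1ccc(O[Si](C(C)C)(C(C)C)C(C)C)c(OC)c1)O2 | intermediate
29 | lithium enolate of the (4S,5S)-4-(2-aryl-1,3-dithian-2-yl)-5-menthyloxy lactone | [Li]OC1=C[C@H](C2(SCCCS2)c2cc(OC)c3c(c2)[C@@H](CO[Si](C)(C)C(C)(C)C)[C@H](c2ccc(O[Si](C(C)C)(C(C)C)C(C)C)c(OC)c2)O3)[C@@H](O[C@H]2C[C@@H](C)CC[C@@H]2C(C)C)O1 | intermediate
30 | (3S,4S,5S)-3-benzyl-4-dithianyl-5-menthyloxy lactone (full name in step 17) | COc1cc([C@@H](O[Si](C)(C)C(C)(C)C)[C@H](CO[Si](C)(C)C(C)(C)C)c2cc(C[C@@H]3C(=O)O[C@H](O[C@H]4C[C@@H](C)CC[C@@H]4C(C)C)[C@H]3C3(SCCCS3)c3cc(OC)c4c(c3)[C@@H](CO[Si](C)(C)C(C)(C)C)[C@H](c3ccc(O[Si](C(C)C)(C(C)C)C(C)C)c(OC)c3)O4)cc(OC)c2O[Si](C)(C)C(C)(C)C)ccc1O[Si](C(C)C)(C(C)C)C(C)C | intermediate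
31 | (3S,4S,5S)-3,4-dibenzyl-5-menthyloxy lactone (full name in step 18) | COc1cc([C@@H](O[Si](C)(C)C(C)(C)C)[C@H](CO[Si](C)(C)C(C)(C)C)c2cc(C[C@@H]3C(=O)O[C@H](O[C@H]4C[C@@H](C)CC[C@@H]4C(C)C)[C@H]3Cc3cc(OC)c4c(c3)[C@@H](CO[Si](C)(C)C(C)(C)C)[C@H](c3ccc(O[Si](C(C)C)(C(C)C)C(C)C)c(OC)c3)O4)cc(OC)c2O[Si](C)(C)C(C)(C)C)ccc1O[Si](C(C)C)(C(C)C)C(C)C | intermediate
32 | potassium salt of the ring-opened 4-oxobutanoate (C5 aldehyde, C2 carboxylate) from 31 | COc1cc([C@@H](O[Si](C)(C)C(C)(C)C)[C@H](CO[Si](C)(C)C(C)(C)C)c2cc(C[C@H](C(=O)[O-])[C@@H](C=O)Cc3cc(OC)c4c(c3)[C@@H](CO[Si](C)(C)C(C)(C)C)[C@H](c3ccc(O[Si](C(C)C)(C(C)C)C(C)C)c(OC)c3)O4)cc(OC)c2O[Si](C)(C)C(C)(C)C)ccc1O[Si](C(C)C)(C(C)C)C(C)C.[K+] | intermediate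
33 | potassium salt of the corresponding 4-hydroxybutanoate | COc1cc([C@@H](O[Si](C)(C)C(C)(C)C)[C@H](CO[Si](C)(C)C(C)(C)C)c2cc(C[C@H](C(=O)[O-])[C@@H](CO)Cc3cc(OC)c4c(c3)[C@@H](CO[Si](C)(C)C(C)(C)C)[C@H](c3ccc(O[Si](C(C)C)(C(C)C)C(C)C)c(OC)c3)O4)cc(OC)c2O[Si](C)(C)C(C)(C)C)ccc1O[Si](C(C)C)(C(C)C)C(C)C.[K+] | intermediate
34 | (3S,4S)-hexasilylated trans-dibenzylbutyrolactone (full name in step 19) | COc1cc([C@@H](O[Si](C)(C)C(C)(C)C)[C@H](CO[Si](C)(C)C(C)(C)C)c2cc(C[C@@H]3C(=O)OC[C@H]3Cc3cc(OC)c4c(c3)[C@@H](CO[Si](C)(C)C(C)(C)C)[C@H](c3ccc(O[Si](C(C)C)(C(C)C)C(C)C)c(OC)c3)O4)cc(OC)c2O[Si](C)(C)C(C)(C)C)ccc1O[Si](C(C)C)(C(C)C)C(C)C | intermediate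
35 | CNP0186558.3 | COc1cc([C@@H](O)[C@H](CO)c2cc(C[C@@H]3C(=O)OC[C@H]3Cc3cc(OC)c4c(c3)[C@@H](CO)[C@H](c3ccc(O)c(OC)c3)O4)cc(OC)c2O)ccc1O | target

**Step count and risks**

Total steps: 20. Longest linear sequence: 15 steps (1 → 35 through either branch: steps 1–4, 6–9, then 10–12 or 13–15, then 17–20).

Steps most likely to fail:

- Step 17. The conjugate addition may be incomplete or reversible, and proton transfer may occur before the slow benzylation of a hindered enolate by a large electrophile, costing trans selectivity or leaving C3 unalkylated. Fallback, setting out from 19 and 27: the lithiated dithiane would be added to 27 as before but the enolate quenched with NH4Cl, giving (4S,5S)-4-(2-aryl-1,3-dithian-2-yl)-5-menthyloxydihydrofuran-2(3H)-one F6. Nickel boride desulfurization would give the benzyl lactone acetal F7, and NaBH4/KOH followed by acid the (S)-4-(arylmethyl)butyrolactone F8. Deprotonation of this isolated lactone (LiN(i-Pr)2, THF, −78 °C) and alkylation with 24 (DMPU), trans to the C4 substituent, would rejoin the route at 34.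

- Step 6. Anti simple selectivity or facial selectivity may erode with an aryl-substituted enolate and an electron-rich, weakly electrophilic aldehyde, and retro-aldol may occur during desilylation. Fallback, setting out from 5: the mixed anhydride 7 would be coupled with (R)-4-benzyl-2-oxazolidinone to give the enantiomeric-auxiliary imide F1. A boron syn-aldol (Bu2BOTf, i-Pr2NEt, CH2Cl2, −78 → 0 °C) with 10 would give the (2R,3R) syn adduct F2, which has the required configuration at the aryl-bearing carbon and the epimeric carbinol. LiBH4 would give the (1R,2S) syn diol F3 and t-BuMe2SiCl its primary silyl ether F4. Mitsunobu inversion with 4-nitrobenzoic acid would give the (1S) 4-nitrobenzoate F5, and brief methanolysis (K2CO3, MeOH, 0 °C) would rejoin the route at 14.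

- Step 18. Borohydride may reduce the lactone acetal carbonyl, and nickel may hydrogenolyse the benzylic C–O bond of the dihydrofuran during desulfurization. Fallback, setting out from 30: the menthyloxy group would be removed first (NaBH4, KOH, then acid as in step 19) to give the (3S,4S) dithiane-bearing lactone F9. Radical C–S cleavage with Bu3SnH and azobisisobutyronitrile in toluene at reflux, which uses neither hydride nor a metal surface, would then rejoin the route at 34.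

Further compounds

F1 | step 6 | (R)-3-[2-(2-allyloxy-5-bromo-3-methoxyphenyl)acetyl]-4-benzyloxazolidin-2-one | COc1cc(Br)cc(CC(=O)N2C(=O)OC[C@H]2Cc2ccccc2)c1OCC=C
F2 | step 6 | (R)-4-benzyl-3-[(2R,3R)-2-(2-allyloxy-5-bromo-3-methoxyphenyl)-3-hydroxy-3-(3-methoxy-4-TIPSO-phenyl)propanoyl]oxazolidin-2-one | COc1cc([C@H](O)[C@H](C(=O)N2C(=O)OC[C@H]2Cc2ccccc2)c2cc(Br)cc(OC)c2OCC=C)ccc1O[Si](C(C)C)(C(C)C)C(C)C
F3 | step 6 | (1R,2S)-2-(2-allyloxy-5-bromo-3-methoxyphenyl)-1-(3-methoxy-4-TIPSO-phenyl)propane-1,3-diol | COc1cc([C@H](O)[C@H](CO)c2cc(Br)cc(OC)c2OCC=C)ccc1O[Si](C(C)C)(C(C)C)C(C)C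
F4 | step 6 | (1R,2S)-2-(2-allyloxy-5-bromo-3-methoxyphenyl)-3-(TBSO)-1-(3-methoxy-4-TIPSO-phenyl)propan-1-ol | COc1cc([C@H](O)[C@H](CO[Si](C)(C)C(C)(C)C)c2cc(Br)cc(OC)c2OCC=C)ccc1O[Si](C(C)C)(C(C)C)C(C)C
F5 | step 6 | (1S,2S)-2-(2-allyloxy-5-bromo-3-methoxyphenyl)-3-(TBSO)-1-(3-methoxy-4-TIPSO-phenyl)propyl 4-nitrobenzoate | COc1cc([C@@H](OC(=O)c2ccc(cc2)[N+](=O)[O-])[C@H](CO[Si](C)(C)C(C)(C)C)c2cc(Br)cc(OC)c2OCC=C)ccc1O[Si](C(C)C)(C(C)C)C(C)C
F6 | step 17 | (4S,5S)-4-{2-[(2R,3S)-3-(TBSO-methyl)-7-methoxy-2-(3-methoxy-4-TIPSO-phenyl)-2,3-dihydrobenzofuran-5-yl]-1,3-dithian-2-yl}-5-menthyloxydihydrofuran-2(3H)-one | O=C1C[C@H](C2(SCCCS2)c2cc(OC)c3c(c2)[C@@H](CO[Si](C)(C)C(C)(C)C)[C@H](c2ccc(O[Si](C(C)C)(C(C)C)C(C)C)c(OC)c2)O3)[C@@H](O[C@H]2C[C@@H](C)CC[C@@H]2C(C)C)O1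
F7 | step 17 | (4S,5S)-4-{[(2R,3S)-3-(TBSO-methyl)-7-methoxy-2-(3-methoxy-4-TIPSO-phenyl)-2,3-dihydrobenzofuran-5-yl]methyl}-5-menthyloxydihydrofuran-2(3H)-one | O=C1C[C@H](Cc2cc(OC)c3c(c2)[C@@H](CO[Si](C)(C)C(C)(C)C)[C@H](c2ccc(O[Si](C(C)C)(C(C)C)C(C)C)c(OC)c2)O3)[C@@H](O[C@H]2C[C@@H](C)CC[C@@H]2C(C)C)O1
F8 | step 17 | (S)-4-{[(2R,3S)-3-(TBSO-methyl)-7-methoxy-2-(3-methoxy-4-TIPSO-phenyl)-2,3-dihydrobenzofuran-5-yl]methyl}dihydrofuran-2(3H)-one | O=C1C[C@H](Cc2cc(OC)c3c(c2)[C@@H](CO[Si](C)(C)C(C)(C)C)[C@H](c2ccc(O[Si](C(C)C)(C(C)C)C(C)C)c(OC)c2)O3)CO1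
F9 | step 18 | (3S,4S)-3-benzyl-4-(2-aryl-1,3-dithian-2-yl)dihydrofuran-2(3H)-one, that is 30 without the menthyloxy group | COc1cc([C@@H](O[Si](C)(C)C(C)(C)C)[C@H](CO[Si](C)(C)C(C)(C)C)c2cc(C[C@@H]3C(=O)OC[C@H]3C3(SCCCS3)c3cc(OC)c4c(c3)[C@@H](CO[Si](C)(C)C(C)(C)C)[C@H](c3ccc(O[Si](C(C)C)(C(C)C)C(C)C)c(OC)c3)O4)cc(OC)c2O[Si](C)(C)C(C)(C)C)ccc1O[Si](C(C)C)(C(C)C)C(C)C
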